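**Retrosynthetic overview**

1. The target is taken back, by one dehydrogenation, to the ring-A dihydro compound 11, in which ring A is a cyclohexane-1,3-dione derivative. C7 is a ketone (no protecting group), and both prenyl groups come from enolate C-alkylations.
2. In 11 the heterocycle is disconnected at C4–C4a and O1–C8a. This gives the dianion of 2,4-diprenylcyclohexane-1,3-dione 4 and the (S)-β-lactone 9.
3. Enabling feature: the unit O1–C2–C3–C4(=O) is a β-lactone in disguise, and it is closed through the vinylogous ester O1–C8a=C4a–C4=O. With ring A at the 1,3-dione level (oxygens at C7 and C8a), C4a is a carbanion site and C8a a carbonyl that can take up the lactone oxygen.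
4. The four-membered oxetanone ring (O1, C2, C3, C4) is therefore enlarged by the two ring-A atoms C4a and C8a to the six-membered pyranone. C2 is set earlier by asymmetric hydrogenation, and its O1–C2 bond is never broken.
5. Ring order: ring B (bought), oxetanone ring (step 5), ring A as dione (bought, alkylated twice), pyranone ring by ring expansion (step 6), ring A aromatised last (step 7).

Key step: step 6

Remark on stereochemistry: C4 of 4 and C6/C8 of 10 and 11 are epimerisable α-carbonyl centres that disappear on aromatisation. These compounds are carried as mixtures and drawn without configuration at those atoms; only C2 is controlled.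

Remark on notation: lithium enolates and dianions are treated as the anions of the numbered diones and carry no numbers of their own.

**Step 1**
Reactants: 1 cyclohexane-1,3-dione; 2 prenyl bromide (1-bromo-3-methylbut-2-ene)
Product: 3 2-(3-methylbut-2-en-1-yl)cyclohexane-1,3-dione
Conditions: KOH (1 equiv), H2O, 0 °C → rt; acidify
Reagents that add atoms: none
Why: C-alkylation of the 1,3-dione enolate by SN2 at the primary allylic bromide; in water the enolate oxygens are hydrogen-bonded, which favours C2- over O-alkylation.

**Step 2**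
Reactants: 3 2-(3-methylbut-2-en-1-yl)cyclohexane-1,3-dione; 2 prenyl bromide
Product: 4 2,4-bis(3-methylbut-2-en-1-yl)cyclohexane-1,3-dione
Conditions: LDA (2.2 equiv), THF–DMPU, −78 → 0 °C; 2 (1.0 equiv), −78 °C → rt; aq. HCl
Reagents that add atoms: none
Why: γ-Alkylation of a β-diketone dianion: after the C2 enolate is formed, the second deprotonation gives the C4 carbanion, which is the most nucleophilic site and is alkylated by SN2; the new C4 centre is racemic by design.

**Step 3**
Reactants: 5 ethyl 3-(3,4-dimethoxyphenyl)-3-oxopropanoate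
Product: 6 ethyl (3S)-3-(3,4-dimethoxyphenyl)-3-hydroxypropanoate
Conditions: H2 (50 bar), RuCl2[(R)-BINAP] (0.5 mol %), EtOH, 60 °C
Reagents that add atoms: none
Why: Noyori asymmetric hydrogenation of a β-keto ester: the ester-chelated ketone is reduced on one face in the chiral Ru–BINAP pocket, and the (R)-ligand is expected to give the (S)-carbinol, as with other aryl β-keto esters such as ethyl benzoylacetate.

**Step 4**
Reactants: 6 ethyl (3S)-3-(3,4-dimethoxyphenyl)-3-hydroxypropanoate
Product: 7 (3S)-3-(3,4-dimethoxyphenyl)-3-hydroxypropanoic acid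
Conditions: LiOH, THF–H2O, 0 °C; cold 1 M HCl to pH 3
Reagents that add atoms: lithium hydroxide, [Li+].[OH-]
Why: Ester saponification; the carbinol centre is not involved, and the cold, weakly acidic work-up avoids ionisation of the electron-rich benzylic alcohol (the acid may be recrystallised to raise the ee if needed).

**Step 5**
Reactants: 7 (3S)-3-(3,4-dimethoxyphenyl)-3-hydroxypropanoic acid
Product: 9 (4S)-4-(3,4-dimethoxyphenyl)oxetan-2-one, via mixed carboxylic benzenesulfonic anhydride 8 (not isolated)
Conditions: PhSO2Cl (2 equiv), pyridine, 0–4 °C; cold work-up, used at once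
Reagents that add atoms: none
Why: β-Lactonisation by carboxyl activation: the carboxylate is sulfonylated faster than the secondary alcohol, and the hydroxyl closes the four-membered ring by 4-exo-trig attack on the activated acyl carbon, so the C–O bond at the stereocentre is not broken and (S) is retained.

**Step 6**
Reactants: 4 2,4-bis(3-methylbut-2-en-1-yl)cyclohexane-1,3-dione; 9 (4S)-4-(3,4-dimethoxyphenyl)oxetan-2-one
Product: 11 (2S)-2-(3,4-dimethoxyphenyl)-6,8-bis(3-methylbut-2-en-1-yl)-2,3,5,6-tetrahydro-4H-chromene-4,7(8H)-dione, via open-chain hydroxy triketone 10 (not isolated)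
Conditions: 4 (2.2 equiv), LDA (4.4 equiv), THF–DMPU, −78 → 0 → −78 °C; 9, −78 → −40 °C; AcOH; then TFA (10 mol %), 4 Å MS, CH2Cl2, 0 °C → rt
Reagents that add atoms: none
Why: The kinetic dianion of 4 carries its carbanion at C6, the only unsubstituted α′-CH2 (future C4a), and attacks the strained lactone carbonyl of 9 as in the Claisen-type γ-acylation of β-diketone dianions by esters; collapse of the tetrahedral intermediate breaks the acyl C4–O1 bond and never touches O1–C2, so C2 keeps its (S) configuration. The second equivalent of dianion removes the now doubly activated C4a–H, which enolises the new C4 ketone and so blocks retro-aldol loss of the aryl carbinol. After protonation to 10, O1–H adds to the C8a carbonyl in a 6-exo-trig closure and loss of water gives the vinylogous ester O1–C8a=C4a–C4=O, the same cyclodehydration that converts δ-hydroxy-β-diketones into 2,3-dihydro-4H-pyran-4-ones. In net terms C4a and C8a are inserted into the acyl–oxygen bond of the four-membered lactone, which becomes the six-membered pyranone (ring expansion by two atoms) while rings A and B are joined. No stereocentre of consequence is formed, because C6 and C8 are epimerisable and are erased in step 7. The step needs acyl- over alkyl-oxygen attack on the lactone and C- over O-acylation, which the hard lithium carbanion at −78 °C should secure, and cyclisation faster than ionisation of the benzylic carbinol, for which only catalytic TFA at 0 °C is used.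

**Step 7**
Reactants: 11 (2S)-2-(3,4-dimethoxyphenyl)-6,8-bis(3-methylbut-2-en-1-yl)-2,3,5,6-tetrahydro-4H-chromene-4,7(8H)-dione
Product: 12 (2S)-2-(3,4-dimethoxyphenyl)-7-hydroxy-6,8-bis(3-methylbut-2-en-1-yl)-2,3-dihydro-4H-chromen-4-one (IN0946)
Conditions: DDQ (1.0 equiv), CH2Cl2–dioxane, 0 °C → rt
Reagents that add atoms: none
Why: Aromatisation by dehydrogenation: 11 is in equilibrium with its 7-hydroxy-5,6-dihydro dienol, an electron-rich dihydroresorcinol, from which DDQ abstracts hydride at C5/C6 and a proton is lost to give the phenol; the C6 and C8 centres vanish and C2 should be untouched at this temperature.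

**Compound list**

1 | cyclohexane-1,3-dione | O=C1CCCC(=O)C1 | starting material
2 | prenyl bromide (1-bromo-3-methylbut-2-ene) | CC(C)=CCBr | starting material
3 | 2-(3-methylbut-2-en-1-yl)cyclohexane-1,3-dione | O=C1CCCC(=O)C1CC=C(C)C | intermediate
4 | 2,4-bis(3-methylbut-2-en-1-yl)cyclohexane-1,3-dione (racemic at C4) | O=C1CCC(CC=C(C)C)C(=O)C1CC=C(C)C | intermediate
5 | ethyl 3-(3,4-dimethoxyphenyl)-3-oxopropanoate | CCOC(=O)CC(=O)c1ccc(OC)c(OC)c1 | starting material
6 | ethyl (3S)-3-(3,4-dimethoxyphenyl)-3-hydroxypropanoate | COc1ccc([C@@H](O)CC(=O)OCC)cc1OC | intermediate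
7 | (3S)-3-(3,4-dimethoxyphenyl)-3-hydroxypropanoic acid | COc1ccc([C@@H](O)CC(=O)O)cc1OC | intermediate
8 | (3S)-3-(3,4-dimethoxyphenyl)-3-hydroxypropanoic benzenesulfonic anhydride | COc1ccc([C@@H](O)CC(=O)OS(=O)(=O)c2ccccc2)cc1OC | intermediate (not isolated)
9 | (4S)-4-(3,4-dimethoxyphenyl)oxetan-2-one | COc1ccc([C@@H]2CC(=O)O2)cc1OC | intermediate
10 | 6-[(3S)-3-(3,4-dimethoxyphenyl)-3-hydroxypropanoyl]-2,4-bis(3-methylbut-2-en-1-yl)cyclohexane-1,3-dione | COc1ccc([C@@H](O)CC(=O)C2CC(CC=C(C)C)C(=O)C(CC=C(C)C)C2=O)cc1OC | intermediate (not isolated)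
11 | (2S)-2-(3,4-dimethoxyphenyl)-6,8-bis(3-methylbut-2-en-1-yl)-2,3,5,6-tetrahydro-4H-chromene-4,7(8H)-dione (C6/C8 epimers and enol tautomers) | COc1ccc([C@@H]2CC(=O)C3=C(O2)C(CC=C(C)C)C(=O)C(CC=C(C)C)C3)cc1OC | intermediate
12 | (2S)-2-(3,4-dimethoxyphenyl)-7-hydroxy-6,8-bis(3-methylbut-2-en-1-yl)-2,3-dihydro-4H-chromen-4-one (IN0946) | COc1ccc([C@@H]2CC(=O)c3cc(CC=C(C)C)c(O)c(CC=C(C)C)c3O2)cc1OC | target

**Step count**

Total: 7 steps. Longest linear sequence: 5 steps (steps 3, 4, 5, 6, 7).

**Steps most likely to fail**

Step 6. The strongly basic dianion may take a proton from the lactone α-CH2, after which the lactone enolate opens by β-elimination to the cinnamate. It may also attack the benzylic carbon (alkyl–oxygen cleavage). In the acid stage, ionisation of the benzylic carbinol may compete with hemiketal formation and erode the ee.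
Fallback, from 6 and 4, returning at 11: the pyranone is closed from an open chain instead. Hydroxy ester 6 would be silylated (TBSOTf, 2,6-lutidine, CH2Cl2, −78 °C) to ethyl (3S)-3-[(tert-butyldimethylsilyl)oxy]-3-(3,4-dimethoxyphenyl)propanoate F1. The dianion of 4 (LDA, THF–DMPU) would then be C-acylated by this unstrained ester at −78 → 0 °C to give 6-[(3S)-3-[(tert-butyldimethylsilyl)oxy]-3-(3,4-dimethoxyphenyl)propanoyl]-2,4-bis(3-methylbut-2-en-1-yl)cyclohexane-1,3-dione F2. Aqueous HF in MeCN at 0 °C would remove the silyl group and cyclodehydrate to 11.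

Step 7. DDQ may go on to abstract hydride from the ortho-prenyl CH2 of the newly formed phenol (o-quinone methide, then 2H-chromene closure) or from C2–H (flavone formation and loss of the stereocentre).
Fallback, from 11, returning at 12: the phenol is generated already protected. Soft enolisation of 11 (TBSOTf 1.05 equiv, Et3N, CH2Cl2, −78 → 0 °C) should give the silyl dienol ether (2S)-7-[(tert-butyldimethylsilyl)oxy]-2-(3,4-dimethoxyphenyl)-6,8-bis(3-methylbut-2-en-1-yl)-2,3,5,6-tetrahydro-4H-chromen-4-one F3. This siloxy-cyclohexadiene would be dehydrogenated with DDQ and 2,6-lutidine at −40 °C to the aryl silyl ether (2S)-7-[(tert-butyldimethylsilyl)oxy]-2-(3,4-dimethoxyphenyl)-6,8-bis(3-methylbut-2-en-1-yl)-2,3-dihydro-4H-chromen-4-one F4, which cannot form an o-quinone methide. HF·pyridine in THF at 0 °C would then release 12.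

Step 5. The benzylic hydroxyl may be sulfonylated instead of the carboxyl group, followed by ionisation with racemisation or decarboxylative fragmentation to 3,4-dimethoxystyrene. The electron-rich lactone may also lose CO2 on silica or on warming.
Fallback, from 7, returning at 9: activation is moved to a group that cannot touch the hydroxyl. Acid 7 would be converted (PhSH, EDC·HCl, HOBt, CH2Cl2, 0 °C) into S-phenyl (3S)-3-(3,4-dimethoxyphenyl)-3-hydroxypropanethioate F5. Thiophilic activation of the thioester (AgO2CCF3, Na2HPO4, MeCN, rt) under buffered, non-acidic conditions would let the free hydroxyl close the lactone with retention to give 9.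

**Further compounds**

F1 | step 6 | ethyl (3S)-3-[(tert-butyldimethylsilyl)oxy]-3-(3,4-dimethoxyphenyl)propanoate | COc1ccc([C@@H](O[Si](C)(C)C(C)(C)C)CC(=O)OCC)cc1OC
F2 | step 6 | 6-[(3S)-3-[(tert-butyldimethylsilyl)oxy]-3-(3,4-dimethoxyphenyl)propanoyl]-2,4-bis(3-methylbut-2-en-1-yl)cyclohexane-1,3-dione | COc1ccc([C@@H](O[Si](C)(C)C(C)(C)C)CC(=O)C2CC(CC=C(C)C)C(=O)C(CC=C(C)C)C2=O)cc1OC
F3 | step 7 | (2S)-7-[(tert-butyldimethylsilyl)oxy]-2-(3,4-dimethoxyphenyl)-6,8-bis(3-methylbut-2-en-1-yl)-2,3,5,6-tetrahydro-4H-chromen-4-one | COc1ccc([C@@H]2CC(=O)C3=C(O2)C(CC=C(C)C)=C(O[Si](C)(C)C(C)(C)C)C(CC=C(C)C)C3)cc1OC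
F4 | step 7 | (2S)-7-[(tert-butyldimethylsilyl)oxy]-2-(3,4-dimethoxyphenyl)-6,8-bis(3-methylbut-2-en-1-yl)-2,3-dihydro-4H-chromen-4-one | COc1ccc([C@@H]2CC(=O)c3cc(CC=C(C)C)c(O[Si](C)(C)C(C)(C)C)c(CC=C(C)C)c3O2)cc1OC
F5 | step 5 | S-phenyl (3S)-3-(3,4-dimethoxyphenyl)-3-hydroxypropanethioate | COc1ccc([C@@H](O)CC(=O)Sc2ccccc2)cc1OC
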